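In a one-step world, starting material and partner make target at a fixed selectivity, and the order of charging is no term of the trade. One colleague holds this view of the flasks below: the target stands flat from the first readings, near 57.8 % in violet.

| flask | starting material | partner | protic impurity | remark | time |
|---|---|---|---|---|---|
| violet | 5 mM | 4.75 mM | 1 mM | run made earlier |  |
| blue | 5 mM | 4.75 mM | 0.67 mM | run made earlier |  |
| ochre | 5 mM | 4.75 mM | 1.5 mM | run made earlier |  |
| Saturday's | 5.0 mM | 4.75 mM (fed, over 1.5 min) | 1.00 mM | all else is in the flask from the start; the feed brings no volume worth counting | 4.0 min |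
| Sunday's | 5.0 mM | 4.75 mM | 1.00 mM | everything together at the start | 4.0 min |
| Tuesday's | 5.0 mM (fed, over 1.5 min) | 4.75 mM | 1.00 mM | all else is in the flask from the start; the feed brings no volume worth counting | 4.0 min |

| run | time / min | side product / % | target / % |
|---|---|---|---|
| violet | 0.167 | 6.7 | 57.8 |
| violet | 0.500 | 13.8 | 57.0 |
| violet | 0.833 | 16.5 | 56.8 |
| violet | 1.33 | 19.9 | 57.2 |
| violet | 2.00 | 21.7 | 57.7 |
| violet | 2.50 | 22.7 | 57.8 |
| blue | 0.417 | 13.4 | 58.0 |
| blue | 0.833 | 21.2 | 57.5 |
| blue | 1.33 | 24.1 | 58.7 |
| blue | 1.50 | 25.3 | 59.1 |
| blue | 2.00 | 26.4 | 58.7 |
| blue | 2.50 | 27.6 | 58.3 |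
| ochre | 0.417 | 9.8 | 54.5 |
| ochre | 0.833 | 12.5 | 55.8 |
| ochre | 1.33 | 14.2 | 56.3 |
| ochre | 1.50 | 14.9 | 55.9 |
| ochre | 2.00 | 14.6 | 55.3 |
| ochre | 2.50 | 14.3 | 56.0 |

(standard deviation of a reading: 0.5 percentage points)

- the analysis behind the earlier runs scatters by 0.5 percentage points, standard deviation

- the flask that comes out highest in amount of side product, in percent of the starting material charged, or "all alike" when all lie within 1.5 percentage points (Saturday's / Sunday's / Tuesday's / all alike)
- side product at the end, in percent of the starting material charged, Saturday's
- side product at the end, in percent of the starting material charged, Sunday's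
- side product at the end, in percent of the starting material charged, Tuesday's

The other colleague books the charge, not the product. The protic impurity is taken to claim its equivalent of starting material, 20.0 % of the charge in violet. Violet's last reading then leaves 22.2 %, and the remainder, the percent of the charge left once target and the impurity's equivalent are struck off, is read as the side product to expect. Blue's last reading gives 28.3 % against a read 27.6 %, and ochre's gives 14.0 % against 14.3 %, with a scatter of 0.5 percentage points.

So the dispute narrows to the target made per partner charged, a reading of 60.8 % in violet. The first colleague holds it fixed, which puts the three flasks near the remainder. The second expects it to move with the dosing, and the forecast stands on that side: Tuesday's highest, with 42 % for Saturday's, 23 % for Sunday's and 72 % for Tuesday's. Its ground for Tuesday's is “Feeding starting material means it arrives after the partner has died”.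

The flasks end at 50.6 % for Saturday's, 22.5 % for Sunday's and 74.4 % for Tuesday's, so Tuesday's is highest, and the one-step view holds for Sunday's, charged together, beside the remainder of 22.2 %. Saturday's ended with 29.4 % of target against 57.4 % in Sunday's. Put into the remainder, Saturday's target gives 50.6 %, while the forecast's 42 % corresponds to a target of 38.0 %.

    starting material + partner → target (k = 151 /M/s)
    starting material → side product (k = 0.0229 /s)
    starting material + protic impurity → quenched substrate (k = 127 /M/s)
    partner → decomposed reagent (k = 0.267 /s)

Take Sunday's flask with 1.9 mM of partner. At violet's share the target is 23.1 %, so the remainder is 56.9 %. The computed flask gives 53.9 % of side product, with 25.9 % of target.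

The readings come from a simulation with constants of no real substance, and the scatter is random.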